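The earlier runs and the new flask were generated by integration with constants of no real substance, and the scatter is random.

In a one-step world, with the rate in proportion to Ctl and to Sbt, Ptn held at its charge, Ctl lasting and Sbt going to Pdt and nowhere else, halving the Ctl charge would slow a flask's clock and do nothing more. We therefore follow a flask's reach: minus the natural logarithm of the share of the Sbt charge not found as Pdt. In that world, reach goes with the Ctl charge to the power one.

| setting | north | south | south-west | east |
|---|---|---|---|---|
| Sbt | 0.250 M | 0.130 M | 0.250 M | 0.250 M |
| Ptn | 0.750 M | 0.630 M | 0.750 M | 0.750 M |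
| Ctl | 0.00500 M | 0.00500 M | 0.00250 M | 7.70 × 10⁻⁴ M |
| time |  |  |  | 12 h |

| run | time / h | [Pdt] / M |
|---|---|---|
| north run | 1.7 | 0.0528 |
| north run | 3.4 | 0.0755 |
| north run | 5.1 | 0.0877 |
| north run | 6.9 | 0.0958 |
| north run | 8.6 | 0.1004 |
| north run | 10 | 0.1031 |
| north run | 12 | 0.1045 |
| south run | 1.7 | 0.0258 |
| south run | 3.4 | 0.0391 |
| south run | 5.1 | 0.0475 |
| south run | 6.9 | 0.0534 |
| south run | 8.6 | 0.0553 |
| south run | 10 | 0.0566 |
| south run | 12 | 0.0592 |
| south-west run | 1.7 | 0.0324 |
| south-west run | 3.4 | 0.0490 |
| south-west run | 5.1 | 0.0595 |
| south-west run | 6.9 | 0.0680 |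
| south-west run | 8.6 | 0.0714 |
| south-west run | 10 | 0.0733 |
| south-west run | 12 | 0.0771 |

(each reading ± 0.001 M)

- how the opening rate goes with [Ctl] round the charge of the north run: the exponent of the rate at two percent of Sbt gone to Pdt
- Pdt in the east run at 12 h, as a share of the Sbt charged

- Overall: Sbt + Ptn -> Pdt, with Ctl as catalyst.
- Constant volume, constant temperature.
- "The second partner" is Ptn.
- An order is taken over about fifteen percent of the charge, up and down.

Take north and its neighbour south-west, alike but for half the Ctl, with Sbt the limiting reagent in both, its charge being less than that of Ptn. By 1.7 h, south-west has made 0.614 of north's Pdt. From 5.1 h to 12 h, north gains 6.72% of its Sbt charge and south-west 7.04%, alike within the scatter. So at 12 h north reads 41.8% of its Sbt charge and south-west 30.8%, because north's lead of 11.3% of the charge, more than south-west's later gain, was won by 5.1 h.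

In reach, north stands at 0.541 and south-west at 0.369 at 12 h. We carry the late exponent, the power of the Ctl charge that reach follows at that time between flasks of equal Sbt and Ptn charge: 0.554. The same reading at 1.7 h gives 0.773, our estimate for the opening.

East holds 30.8% of south-west's Ctl charge. Stepping down from south-west, the late exponent gives 17.5% of the Sbt charge as Pdt in east at 12 h and the early one 13.8%. We commit to their mean exponent, which gives 15.5%.

The forecast says 0.8 and 15%, a little below our figure for east, on the ground that “the catalyst dies, rather than equilibrium being reached”.

East gives 15.4%, the opening exponent round north's charge is 0.77, and the forecast holds.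

    2 Ctl ⇌ Ctl2, settled at all times (82.70 /M)
    Ctl + Sbt + Ptn → Pdt + Ctl (81.00 /M²/h)
    2 Sbt → Z (0.5904 /M/h)
    2 Ctl → 2 X (51.12 /M/h)

Where two percent of north's Sbt charge had turned to Pdt, south-west ran at 0.57 of north's rate. East's reach at 12 h is 0.167, so from south-west down to east the late exponent reads 0.672, higher than the 0.554 from north to south-west.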